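## Retrosynthetic overview

1. Locants used for the target: C3 (acyloxy carbon), C4 (CHMe), C5 (quaternary), C7 (CHOH), C8 (C=O), C1=C2 and C9=C10 (alkenes). The last two bonds made are C7–O (enolate oxidation) and the ester C–O (Yamaguchi), the latter to (2E,4E,6S)-6-hydroxy-6-methylocta-2,4-dienoic acid (chiral pool; one-pot DIBAL reduction and vinylogous Horner–Wadsworth–Emmons).
2. Ring B is formed second, by aldol condensation of a ring-A ketone that carries a 3-oxobutyl arm on C5. The C1=C2 alkene then comes from Saegusa oxidation of the enone.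
3. Key step: one radical chain makes the C4–CH3 and C5–C6 bonds. A silicon-tethered CH2 radical hung on the C3 oxygen closes onto C4, and the resulting tertiary C5 radical is captured by methyl vinyl ketone. The C3 → C4 → C5 relay gives the all-cis O/Me/Me triad and the quaternary centre.
4. Ring A is formed first, from an arene: m-cresol → p-quinone monoketal → enone → CBS reduction, which sets C3, the only reagent-controlled stereocentre of the core.

Assumption: (S)-2-hydroxy-2-methylbutanoic acid is available commercially as the single enantiomer.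

## Route

Step 1
Reactants: 1 m-cresol (3-methylphenol)
Product: 3 4,4-dimethoxy-3-methylcyclohexa-2,5-dien-1-one, via 4-methoxy-3-methylphenol 2 (not isolated)
Conditions: PhI(OAc)2 (2.2 equiv), MeOH, 0 °C to rt
Reagents that add atoms: methanol, CO
Why: Hypervalent-iodine oxidative dearomatization: PhI(OAc)2 oxidizes the phenol twice at its free para position with capture of methanol each time (first to phenol 2, then to the monoketal), which delivers ring A with its ketone and a masked second ketone next to the methyl-bearing carbon; no stereocentre is formed.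

Step 2
Reactants: 3 4,4-dimethoxy-3-methylcyclohexa-2,5-dien-1-one
Product: 4 4,4-dimethoxy-3-methylcyclohex-2-en-1-one
Conditions: H2 (1 atm), RhCl(PPh3)3 (5 mol %), benzene, rt
Reagents that add atoms: none
Why: Chemoselective homogeneous hydrogenation: RhCl(PPh3)3 saturates the disubstituted C5=C6 bond and leaves the trisubstituted, methyl-bearing C2=C3 bond, as in the reduction of steroidal 1,4-dien-3-ones to 4-en-3-ones; no stereocentre is formed.

Step 3
Reactants: 4 4,4-dimethoxy-3-methylcyclohex-2-en-1-one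
Product: 5 (1S)-4,4-dimethoxy-3-methylcyclohex-2-en-1-ol
Conditions: (R)-1-methyl-3,3-diphenyl-tetrahydro-1H,3H-pyrrolo[1,2-c][1,3,2]oxazaborole ((R)-Me-CBS, 20 mol %), BH3·SMe2 (0.7 equiv), THF, −30 °C
Reagents that add atoms: none
Why: Corey–Bakshi–Shibata reduction: with the alkenyl arm as the large group the (R)-catalyst gives the (S)-carbinol (by the acetophenone model), which is C3 of the target and the stereocentre from which the whole core is relayed.

Step 4
Reactants: 5 (1S)-4,4-dimethoxy-3-methylcyclohex-2-en-1-ol; 6 (bromomethyl)chlorodimethylsilane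
Product: 7 (bromomethyl){[(1S)-4,4-dimethoxy-3-methylcyclohex-2-en-1-yl]oxy}dimethylsilane
Conditions: Et3N (1.5 equiv), 4-(dimethylamino)pyridine (5 mol %), CH2Cl2, 0 °C
Reagents that add atoms: none
Why: O-silylation of the secondary allylic alcohol installs the Nishiyama–Stork radical tether whose CH2 becomes the C4 methyl carbon; the stereocentre and the ketal are untouched under these basic conditions.

Step 5
Reactants: 7 (bromomethyl){[(1S)-4,4-dimethoxy-3-methylcyclohex-2-en-1-yl]oxy}dimethylsilane; 8 methyl vinyl ketone (but-3-en-2-one)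
Product: 10 4-[(3aR,4R,7aS)-5,5-dimethoxy-2,2,4-trimethyloctahydro-1,2-benzoxasilol-4-yl]butan-2-one, via tertiary ring radical 9 (not isolated)
Conditions: Bu3SnH (1.3 equiv, syringe pump 8 h), 2,2'-azobis(isobutyronitrile) (0.2 equiv), 8 (6 equiv), benzene, 80 °C
Reagents that add atoms: none
Why: Tandem radical cyclization–trapping (Nishiyama–Stork cyclization, then Giese addition): after bromine abstraction the silicon-tethered CH2 radical closes 5-exo-trig on the alkene CH, necessarily on the face of the oxygen, to give the nucleophilic tertiary radical 9, which adds to 8 on the face opposite the new ring-fusion CH2 before hydrogen transfer from Bu3SnH, so that the oxygen, the future C4 methyl and the C5 methyl end up all cis and the quaternary centre is formed in the radical step.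

Step 6
Reactants: 10 4-[(3aR,4R,7aS)-5,5-dimethoxy-2,2,4-trimethyloctahydro-1,2-benzoxasilol-4-yl]butan-2-one
Product: 11 4-[(1R,2R,3S)-3-hydroxy-6,6-dimethoxy-1,2-dimethylcyclohexyl]butan-2-one
Conditions: Bu4NF (5 equiv), DMF, 75 °C
Reagents that add atoms: none
Why: Fluoride-mediated protodesilylation of the strained oxasilolane (Stork hydromethylation) turns the CH2–Si arm into the C4 methyl group and frees the C3 hydroxyl with retention at every stereocentre, while the ketal keeps the ring carbonyl masked so that no aldol chemistry can start under the basic conditions.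

Step 7
Reactants: 11 4-[(1R,2R,3S)-3-hydroxy-6,6-dimethoxy-1,2-dimethylcyclohexyl]butan-2-one
Product: 13 (4aR,5R,6S)-6-hydroxy-4a,5-dimethyl-4,4a,5,6,7,8-hexahydronaphthalen-2(3H)-one, via diketone 12 (not isolated)
Conditions: p-toluenesulfonic acid monohydrate (10 mol %), THF–H2O, rt; then KOH (0.5 equiv), MeOH, 60 °C
Reagents that add atoms: none
Why: Acid hydrolysis of the dimethyl ketal to 12 followed by base-mediated intramolecular aldol condensation (the ring-closing half of a Robinson annulation) forms ring B; the quaternary carbon allows only the six-membered enone and none of the three stereocentres is alpha to a carbonyl, so none can epimerize.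

Step 8
Reactants: 13 (4aR,5R,6S)-6-hydroxy-4a,5-dimethyl-4,4a,5,6,7,8-hexahydronaphthalen-2(3H)-one
Product: 16 (4aR,5R,6S)-6-hydroxy-4a,5-dimethyl-4,4a,5,6-tetrahydronaphthalen-2(3H)-one, via bis-silyl dienol ether 14 (not isolated), via silyl ether of the dienone 15 (not isolated)
Conditions: Me3SiOTf (2.5 equiv), Et3N (4 equiv), CH2Cl2, 0 °C to rt; then Pd(OAc)2 (1.1 equiv), MeCN, rt; then 1 M HCl, THF, 0 °C
Reagents that add atoms: none
Why: Saegusa–Ito oxidation: soft enolization gives the heteroannular extended dienol ether 14 (the alcohol is silylated in passing), divalent palladium moves to the gamma carbon and beta-hydride elimination gives the linear dienone 15, whose silyl ether is cleaved on acidic work-up; the stereocentres are untouched.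

Step 9
Reactants: 17 methyl (E)-4-bromobut-2-enoate
Product: 18 methyl (E)-4-(diethoxyphosphoryl)but-2-enoate
Conditions: P(OEt)3 (1.1 equiv), neat, 120 °C
Reagents that add atoms: triethyl phosphite, CCOP(OCC)OCC
Why: Michaelis–Arbuzov reaction of the allylic bromide gives the vinylogous Horner–Wadsworth–Emmons reagent with the E alkene retained.

Step 10
Reactants: 19 (S)-2-hydroxy-2-methylbutanoic acid
Product: 20 methyl (S)-2-hydroxy-2-methylbutanoate
Conditions: MeOH, H2SO4 (cat.), reflux
Reagents that add atoms: methanol, CO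
Why: Fischer esterification; the fully substituted carbinol carbon cannot epimerize, so the (S) centre of the side chain comes unchanged from the chiral pool.

Step 11
Reactants: 20 methyl (S)-2-hydroxy-2-methylbutanoate; 18 methyl (E)-4-(diethoxyphosphoryl)but-2-enoate
Product: 22 methyl (2E,4E,6S)-6-hydroxy-6-methylocta-2,4-dienoate, via hydroxy aldehyde 21 (not isolated)
Conditions: i-Bu2AlH (2.2 equiv), CH2Cl2, −78 °C; then 18 (1.2 equiv) premixed with LiN(SiMe3)2 (1.2 equiv) in THF, −78 °C to rt
Reagents that add atoms: none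
Why: One-pot DIBAL reduction and vinylogous Horner–Wadsworth–Emmons olefination: the chelated aluminium hemiacetal releases aldehyde 21 only in the presence of the lithiated phosphonate, which forms the new C4=C5 bond E-selectively while the E C2=C3 bond is carried in and the tertiary carbinol is untouched.

Step 12
Reactants: 22 methyl (2E,4E,6S)-6-hydroxy-6-methylocta-2,4-dienoate
Product: 23 (2E,4E,6S)-6-hydroxy-6-methylocta-2,4-dienoic acid
Conditions: LiOH (3 equiv), THF–H2O, rt; then 1 M HCl to pH 4, 0 °C
Reagents that add atoms: lithium hydroxide, [Li+].[OH-]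
Why: Saponification of the methyl ester; mild acidification avoids ionization of the tertiary dienylic alcohol.

Step 13
Reactants: 23 (2E,4E,6S)-6-hydroxy-6-methylocta-2,4-dienoic acid; 16 (4aR,5R,6S)-6-hydroxy-4a,5-dimethyl-4,4a,5,6-tetrahydronaphthalen-2(3H)-one
Product: 25 (1R,2S,8aR)-1,8a-dimethyl-6-oxo-1,2,6,7,8,8a-hexahydronaphthalen-2-yl (2E,4E,6S)-6-hydroxy-6-methylocta-2,4-dienoate, via mixed anhydride 24 (not isolated)
Conditions: 2,4,6-trichlorobenzoyl chloride (1.2 equiv), Et3N (1.5 equiv), THF, rt; then 16, 4-(dimethylamino)pyridine (1.5 equiv), toluene, 40 °C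
Reagents that add atoms: none
Why: Yamaguchi esterification through mixed anhydride 24 acylates the hindered secondary allylic alcohol at oxygen with retention at C3, while the tertiary alcohol of the acid is too hindered to compete.

Step 14
Reactants: 25 (1R,2S,8aR)-1,8a-dimethyl-6-oxo-1,2,6,7,8,8a-hexahydronaphthalen-2-yl (2E,4E,6S)-6-hydroxy-6-methylocta-2,4-dienoate
Product: 27 (1R,2S,7R,8aR)-7-hydroxy-1,8a-dimethyl-6-oxo-1,2,6,7,8,8a-hexahydronaphthalen-2-yl (2E,4E,6S)-6-hydroxy-6-methylocta-2,4-dienoate (target), via dipotassium enolate 26 (not isolated)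
Conditions: KN(SiMe3)2 (2.3 equiv), THF, −78 °C; then 2-(phenylsulfonyl)-3-phenyloxaziridine (1.3 equiv), −78 °C; aq. NH4Cl
Reagents that add atoms: 2-(phenylsulfonyl)-3-phenyloxaziridine, O=S(=O)(c1ccccc1)N1OC1c1ccccc1
Why: Davis enolate oxidation: kinetic deprotonation at the alpha' CH2 gives the cross-conjugated enolate 26 (one equivalent of base sits on the tertiary alkoxide), and the oxaziridine delivers oxygen to the face opposite the axial angular methyl, giving the equatorial (7R) hydroxyl, which is also the thermodynamically preferred epimer.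

## Compound list

1 | m-cresol (3-methylphenol) | Cc1cccc(O)c1 | starting material
2 | 4-methoxy-3-methylphenol | COc1ccc(O)cc1C | intermediate
3 | 4,4-dimethoxy-3-methylcyclohexa-2,5-dien-1-one | COC1(OC)C=CC(=O)C=C1C | intermediate
4 | 4,4-dimethoxy-3-methylcyclohex-2-en-1-one | COC1(OC)CCC(=O)C=C1C | intermediate
5 | (1S)-4,4-dimethoxy-3-methylcyclohex-2-en-1-ol | O[C@H]1CCC(OC)(OC)C(C)=C1 | intermediate
6 | (bromomethyl)chlorodimethylsilane | C[Si](C)(Cl)CBr | starting material
7 | (bromomethyl){[(1S)-4,4-dimethoxy-3-methylcyclohex-2-en-1-yl]oxy}dimethylsilane | BrC[Si](C)(C)O[C@H]1CCC(OC)(OC)C(C)=C1 | intermediate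
8 | methyl vinyl ketone (but-3-en-2-one) | CC(=O)C=C | starting material
9 | (3aR,7aS)-5,5-dimethoxy-2,2,4-trimethyloctahydro-1,2-benzoxasilol-4-yl radical | C[Si]1(C)O[C@H]2CCC(OC)(OC)[C](C)[C@H]2C1 | intermediate
10 | 4-[(3aR,4R,7aS)-5,5-dimethoxy-2,2,4-trimethyloctahydro-1,2-benzoxasilol-4-yl]butan-2-one | C[Si]1(C)O[C@H]2CCC(OC)(OC)[C@](C)(CCC(C)=O)[C@H]2C1 | intermediate
11 | 4-[(1R,2R,3S)-3-hydroxy-6,6-dimethoxy-1,2-dimethylcyclohexyl]butan-2-one | O[C@H]1CCC(OC)(OC)[C@](C)(CCC(C)=O)[C@H]1C | intermediate
12 | (2R,3R,4S)-4-hydroxy-2,3-dimethyl-2-(3-oxobutyl)cyclohexan-1-one | O[C@H]1CCC(=O)[C@](C)(CCC(C)=O)[C@H]1C | intermediate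
13 | (4aR,5R,6S)-6-hydroxy-4a,5-dimethyl-4,4a,5,6,7,8-hexahydronaphthalen-2(3H)-one | O[C@H]1CCC2=CC(=O)CC[C@]2(C)[C@H]1C | intermediate
14 | trimethyl{[(4aR,5R,6S)-4a,5-dimethyl-6-(trimethylsilyloxy)-3,4,4a,5,6,7-hexahydronaphthalen-2-yl]oxy}silane | C[Si](C)(C)O[C@H]1CC=C2C=C(O[Si](C)(C)C)CC[C@]2(C)[C@H]1C | intermediate
15 | (4aR,5R,6S)-4a,5-dimethyl-6-(trimethylsilyloxy)-4,4a,5,6-tetrahydronaphthalen-2(3H)-one | C[Si](C)(C)O[C@H]1C=CC2=CC(=O)CC[C@]2(C)[C@H]1C | intermediate
16 | (4aR,5R,6S)-6-hydroxy-4a,5-dimethyl-4,4a,5,6-tetrahydronaphthalen-2(3H)-one | O[C@H]1C=CC2=CC(=O)CC[C@]2(C)[C@H]1C | intermediate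
17 | methyl (E)-4-bromobut-2-enoate | COC(=O)/C=C/CBr | starting material
18 | methyl (E)-4-(diethoxyphosphoryl)but-2-enoate | CCOP(=O)(OCC)C/C=C/C(=O)OC | intermediate
19 | (S)-2-hydroxy-2-methylbutanoic acid | CC[C@](C)(O)C(=O)O | starting material
20 | methyl (S)-2-hydroxy-2-methylbutanoate | CC[C@](C)(O)C(=O)OC | intermediate
21 | (S)-2-hydroxy-2-methylbutanal | CC[C@](C)(O)C=O | intermediate
22 | methyl (2E,4E,6S)-6-hydroxy-6-methylocta-2,4-dienoate | CC[C@](C)(O)/C=C/C=C/C(=O)OC | intermediate
23 | (2E,4E,6S)-6-hydroxy-6-methylocta-2,4-dienoic acid | CC[C@](C)(O)/C=C/C=C/C(=O)O | intermediate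
24 | (2E,4E,6S)-6-hydroxy-6-methylocta-2,4-dienoic 2,4,6-trichlorobenzoic anhydride | CC[C@](C)(O)/C=C/C=C/C(=O)OC(=O)c1c(Cl)cc(Cl)cc1Cl | intermediate
25 | (1R,2S,8aR)-1,8a-dimethyl-6-oxo-1,2,6,7,8,8a-hexahydronaphthalen-2-yl (2E,4E,6S)-6-hydroxy-6-methylocta-2,4-dienoate | CC[C@](C)(O)/C=C/C=C/C(=O)O[C@H]1C=CC2=CC(=O)CC[C@]2(C)[C@H]1C | intermediate
26 | dipotassium salt of 25 (tertiary alkoxide and cross-conjugated C6–C7 enolate) | [K+].[K+].CC[C@](C)([O-])/C=C/C=C/C(=O)O[C@H]1C=CC2=CC([O-])=CC[C@]2(C)[C@H]1C | intermediate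
27 | (1R,2S,7R,8aR)-7-hydroxy-1,8a-dimethyl-6-oxo-1,2,6,7,8,8a-hexahydronaphthalen-2-yl (2E,4E,6S)-6-hydroxy-6-methylocta-2,4-dienoate | CC[C@](C)(O)/C=C/C=C/C(=O)O[C@H]1C=CC2=CC(=O)[C@H](O)C[C@]2(C)[C@H]1C | target

## Step count and risks

Total steps: 14. Longest linear sequence: 10 steps (steps 1 to 8, then 13 and 14); the acid is made in 4 steps (9 to 12).

**Step 5 (radical cyclization–trapping).** The hindered tertiary radical 9 may be reduced by Bu3SnH, or the first-formed CH2 radical may add to 8, before the desired sequence runs. Fallback: split the two bond formations. From 7, Bu3SnH and 2,2'-azobis(isobutyronitrile) without acceptor give the reduced cyclization product (3aR,7aS)-5,5-dimethoxy-2,2,4-trimethyloctahydro-1,2-benzoxasilole F1 as C4 epimers. Bu4NF in DMF then gives (1S,2R)-4,4-dimethoxy-2,3-dimethylcyclohexan-1-ol F2, and aqueous acid gives (3R,4S)-4-hydroxy-2,3-dimethylcyclohexan-1-one F3. Robinson annulation of F3 with 8 (KOH, MeOH; Michael addition at the more substituted alpha carbon anti to the neighbouring methyl, then aldol condensation) comes back to the route at 13. In this fallback the quaternary centre is set by the polar Michael step rather than by the radical.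

**Step 8 (gamma,delta-dehydrogenation).** Soft enolization may give some cross-conjugated dienol ether, and the palladium step would then deliver the wrong dienone. Fallback: change the order and the oxidant. From 13, Yamaguchi esterification with 23 (through 24) gives the saturated-ring ester (1R,2S,8aR)-1,8a-dimethyl-6-oxo-1,2,3,4,6,7,8,8a-octahydronaphthalen-2-yl (2E,4E,6S)-6-hydroxy-6-methylocta-2,4-dienoate F4. Chloranil in refluxing t-BuOH (dienolization and hydride abstraction, as for steroidal 4-en-3-ones to 4,6-dien-3-ones) then gives the linear dienone and comes back to the route at 25.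

**Step 14 (alpha' hydroxylation).** Kinetic enolization may be accompanied by deprotonation at the C3–H (epsilon to the ketone) or by attack on the ester. Fallback: avoid the strong base. From 25, Mn(OAc)3·2H2O in refluxing benzene acetoxylates the alpha' carbon directly and gives (1R,2S,7R,8aR)-7-acetoxy-1,8a-dimethyl-6-oxo-1,2,6,7,8,8a-hexahydronaphthalen-2-yl (2E,4E,6S)-6-hydroxy-6-methylocta-2,4-dienoate F5 as the equatorial acetate. K2CO3 (cat.) in MeOH at 0 °C removes the activated alpha-keto acetate in preference to the hindered dienoate and comes back to the route at 27.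

## Further compounds

F1 | step 5 | (3aR,7aS)-5,5-dimethoxy-2,2,4-trimethyloctahydro-1,2-benzoxasilole (C4 epimers) | C[Si]1(C)O[C@H]2CCC(OC)(OC)C(C)[C@H]2C1
F2 | step 5 | (1S,2R)-4,4-dimethoxy-2,3-dimethylcyclohexan-1-ol (C3 epimers) | O[C@H]1CCC(OC)(OC)C(C)[C@H]1C
F3 | step 5 | (3R,4S)-4-hydroxy-2,3-dimethylcyclohexan-1-one (C2 epimers) | O[C@H]1CCC(=O)C(C)[C@H]1C
F4 | step 8 | (1R,2S,8aR)-1,8a-dimethyl-6-oxo-1,2,3,4,6,7,8,8a-octahydronaphthalen-2-yl (2E,4E,6S)-6-hydroxy-6-methylocta-2,4-dienoate | CC[C@](C)(O)/C=C/C=C/C(=O)O[C@H]1CCC2=CC(=O)CC[C@]2(C)[C@H]1C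
F5 | step 14 | (1R,2S,7R,8aR)-7-acetoxy-1,8a-dimethyl-6-oxo-1,2,6,7,8,8a-hexahydronaphthalen-2-yl (2E,4E,6S)-6-hydroxy-6-methylocta-2,4-dienoate | CC[C@](C)(O)/C=C/C=C/C(=O)O[C@H]1C=CC2=CC(=O)[C@H](OC(C)=O)C[C@]2(C)[C@H]1C
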